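## Retrosynthetic overview

1. Target 27 comes from the bicyclic epoxy enone 23 by chelation-controlled reduction of the C2 ketone, senecioylation and desilylation.
2. 23 comes from the open-chain α′-chloro enone aldehyde 20 by a macrocyclising Darzens condensation: the C1–C11 bond (11-membered carbocycle) and the oxirane C–O bond form in the same operation, and no ring exists before that step.
3. 20 comes from terminal alkyne 16 (hydrozirconation/acylation with 2-chloropropanoyl chloride, then acetal hydrolysis).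
4. 16 comes from aldehyde 9 and the α-branched stabilised ylide 13 by Wittig olefination (C7=C8), ester reduction and silylation.
5. 9 comes from geraniol: copper/NHC-catalysed enantioselective SN2′ alkynylation of geranyl phosphate sets the C5 quaternary centre, and hydroboration–oxidation of the new vinyl group gives the C6–C7 arm.

Numbering: locants C1–C12 in the Why lines are those of the 12-oxabicyclo[9.1.0]dodecane name of the target (C1 and C11 oxirane carbons, C2 carbinol, C5 quaternary carbon, C8 carrying CH2OH).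

Assumption: the antipode of the imidazolinium NHC precursor that gives the S quaternary centre in 5 is used; the sense of induction is confirmed on 5 before scale-up.

## Route

Step 1
Reactants: 1 geraniol
Product: 2 diethyl (2E)-3,7-dimethylocta-2,6-dien-1-yl phosphate
Conditions: ClP(O)(OEt)2, pyridine, DMAP (cat.), CH2Cl2, 0 °C to rt
Reagents that add atoms: diethyl chlorophosphate, CCOP(=O)(Cl)OCC
Why: O-Phosphorylation of the primary allylic alcohol installs the leaving group for copper-catalysed SN2′ substitution without touching the E alkene; no stereocentre is formed.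

Step 2
Reactants: 2 diethyl (2E)-3,7-dimethylocta-2,6-dien-1-yl phosphate; 3 ethynyl(trimethyl)silane
Product: 5 [(3S)-3-ethenyl-3,7-dimethyloct-6-en-1-yn-1-yl](trimethyl)silane, via alkynylalane 4 (not isolated)
Conditions: 3, iBu2AlH, Et3N (5 mol%), hexanes, 55 °C; then 2, CuCl2·2H2O (5 mol%), chiral N-(2-sulfonatoaryl)imidazolinium salt (NHC precursor, 2.5 mol%), THF, −15 °C
Reagents that add atoms: none
Why: Copper/NHC-catalysed enantioselective allylic substitution of a trisubstituted allylic phosphate with an alkynylaluminium reagent (amine-catalysed C–H alumination of the alkyne, then SN2′-selective C–C bond formation) is an established route to alkyne-bearing quaternary centres, and the chiral NHC–copper complex selects the alkene face so that the quaternary carbon (later C5) is formed as S.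

Step 3
Reactants: 5 [(3S)-3-ethenyl-3,7-dimethyloct-6-en-1-yn-1-yl](trimethyl)silane
Product: 8 (3S)-3-ethynyl-3,7-dimethyloct-6-en-1-ol, via alkylborane 6 (not isolated), via silyl alkynol 7 (not isolated)
Conditions: 9-BBN, THF, 0 °C to rt; then NaOH, H2O2, 0 °C; then K2CO3, MeOH, rt
Reagents that add atoms: hydrogen peroxide, OO
Why: 9-BBN hydroborates the monosubstituted vinyl group anti-Markovnikov far faster than the trisubstituted alkene or the silylated alkyne (Brown hydroboration–oxidation), and the alkynyl C–Si bond is cleaved by methanolic base in the same pot; the quaternary centre is not involved.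

Step 4
Reactants: 8 (3S)-3-ethynyl-3,7-dimethyloct-6-en-1-ol
Product: 9 (3S)-3-ethynyl-3,7-dimethyloct-6-enal
Conditions: PhI(OAc)2, TEMPO (10 mol%), CH2Cl2, rt
Reagents that add atoms: none
Why: Oxoammonium (TEMPO) oxidation converts the primary alcohol into the aldehyde without over-oxidation and leaves alkyne and alkene untouched; the aldehyde has no α-stereocentre to lose.

Step 5
Reactants: 10 methyl (triphenyl-λ5-phosphanylidene)acetate; 11 2-(2-bromoethyl)-1,3-dioxolane
Product: 13 methyl 4-(1,3-dioxolan-2-yl)-2-(triphenyl-λ5-phosphanylidene)butanoate, via phosphonium bromide 12 (not isolated)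
Conditions: NaI (cat.), MeCN, 80 °C; then aq. NaOH, CH2Cl2, 0 °C
Reagents that add atoms: none
Why: C-Alkylation of the stabilised ylide by the primary halide (iodide-assisted SN2) gives the α-branched phosphonium salt, which aqueous hydroxide deprotonates to the α-substituted stabilised ylide.

Step 6
Reactants: 9 (3S)-3-ethynyl-3,7-dimethyloct-6-enal; 13 methyl 4-(1,3-dioxolan-2-yl)-2-(triphenyl-λ5-phosphanylidene)butanoate
Product: 14 methyl (2E,5S)-2-[2-(1,3-dioxolan-2-yl)ethyl]-5-ethynyl-5,9-dimethyldeca-2,8-dienoate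
Conditions: toluene, 90 °C
Reagents that add atoms: none
Why: Wittig olefination with an α-branched stabilised ylide gives the trisubstituted enoate with the ester trans to the aldehyde-derived chain (E, normally above 95:5), which is the ring-cis arrangement of C6 and C9 needed at the future C7=C8 bond.

Step 7
Reactants: 14 methyl (2E,5S)-2-[2-(1,3-dioxolan-2-yl)ethyl]-5-ethynyl-5,9-dimethyldeca-2,8-dienoate
Product: 15 (2E,5S)-2-[2-(1,3-dioxolan-2-yl)ethyl]-5-ethynyl-5,9-dimethyldeca-2,8-dien-1-ol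
Conditions: iBu2AlH (2.2 equiv), CH2Cl2, −78 °C; aq. potassium sodium tartrate work-up
Reagents that add atoms: none
Why: 1,2-Reduction of the conjugated ester by the aluminium hydride gives the allylic alcohol with the alkene geometry retained; acetal and alkyne are inert at −78 °C.

Step 8
Reactants: 15 (2E,5S)-2-[2-(1,3-dioxolan-2-yl)ethyl]-5-ethynyl-5,9-dimethyldeca-2,8-dien-1-ol
Product: 16 tert-butyl({(2E,5S)-2-[2-(1,3-dioxolan-2-yl)ethyl]-5-ethynyl-5,9-dimethyldeca-2,8-dien-1-yl}oxy)diphenylsilane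
Conditions: TBDPSCl, imidazole, DMF, rt
Reagents that add atoms: tert-butyl(chloro)diphenylsilane, CC(C)(C)[Si](Cl)(c1ccccc1)c1ccccc1
Why: Silylation protects the primary allylic alcohol as a TBDPS ether that survives acetal hydrolysis, the basic ring closure and hydride reduction.

Step 9
Reactants: 16 tert-butyl({(2E,5S)-2-[2-(1,3-dioxolan-2-yl)ethyl]-5-ethynyl-5,9-dimethyldeca-2,8-dien-1-yl}oxy)diphenylsilane; 17 2-chloropropanoyl chloride (racemic)
Product: 19 (4E,6S,8E)-9-({[tert-butyl(diphenyl)silyl]oxy}methyl)-2-chloro-11-(1,3-dioxolan-2-yl)-6-methyl-6-(4-methylpent-3-en-1-yl)undeca-4,8-dien-3-one (both C2 epimers), via alkenylzirconocene 18 (not isolated)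
Conditions: Cp2Zr(H)Cl, THF, rt; then CuBr·SMe2 (10 mol%), 17, 0 °C to rt
Reagents that add atoms: none
Why: syn-Hydrozirconation of the terminal alkyne puts zirconium on the terminal carbon (E-alkenylzirconocene), and copper-catalysed acylation of this species by the acid chloride proceeds with retention to give the E-enone already carrying the α′-chlorine; the chlorine-bearing carbon is racemic but is planarised by enolisation in step 11.

Step 10
Reactants: 19 (4E,6S,8E)-9-({[tert-butyl(diphenyl)silyl]oxy}methyl)-2-chloro-11-(1,3-dioxolan-2-yl)-6-methyl-6-(4-methylpent-3-en-1-yl)undeca-4,8-dien-3-one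
Product: 20 (4E,7S,8E)-4-({[tert-butyl(diphenyl)silyl]oxy}methyl)-11-chloro-7-methyl-7-(4-methylpent-3-en-1-yl)-10-oxododeca-4,8-dienal (both C11 epimers)
Conditions: PPTS, acetone/H2O (9:1), 60 °C
Reagents that add atoms: water, O
Why: Acid-catalysed transacetalisation/hydrolysis frees the aldehyde while the TBDPS ether, the α′-chloro enone and the trisubstituted alkenes are stable to pyridinium tosylate.

Step 11
Reactants: 20 (4E,7S,8E)-4-({[tert-butyl(diphenyl)silyl]oxy}methyl)-11-chloro-7-methyl-7-(4-methylpent-3-en-1-yl)-10-oxododeca-4,8-dienal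
Product: 23 (1R,3E,5S,7E,11R)-8-({[tert-butyl(diphenyl)silyl]oxy}methyl)-1,5-dimethyl-5-(4-methylpent-3-en-1-yl)-12-oxabicyclo[9.1.0]dodeca-3,7-dien-2-one, via caesium enolate 21 (not isolated), via caesium aldolate 22 (not isolated)
Conditions: Cs2CO3 (3 equiv), MeCN, 40 °C, 20 added by syringe pump over 12 h (final 0.002 M)
Reagents that add atoms: none
Why: Proposed new method: a macrocyclising Darzens condensation in which the caesium enolate of the α-chloro ketone (the only enolisable ketone position, because the enone γ-carbon C5 is quaternary, which also shuts off Favorskii and Michael pathways) adds reversibly to the tethered aldehyde and the chlorohydrin alkoxide closes irreversibly by 3-exo-tet displacement of chloride with inversion at C1, so that the 11-membered carbocycle and the oxirane form in one operation and the base-stable product (no enolisable hydrogen left) drives the equilibria; the closest known reactions are intramolecular Darzens closures of five- to seven-membered rings and macrocyclic aldol or Reformatsky closures; the ring-cis oxirane is expected because its aldolate closes with the two ring bonds gauche, the geometry best accommodated by an 11-membered ring that already holds one E and one ring-cis alkene, and the (1R,11R) face is expected from the C5 centre placing its 4-methylpent-3-enyl chain outside the ring, which is the least secure prediction of the route (diastereomers are separable on silica).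

Step 12
Reactants: 23 (1R,3E,5S,7E,11R)-8-({[tert-butyl(diphenyl)silyl]oxy}methyl)-1,5-dimethyl-5-(4-methylpent-3-en-1-yl)-12-oxabicyclo[9.1.0]dodeca-3,7-dien-2-one
Product: 24 (1S,2S,3E,5S,7E,11R)-8-({[tert-butyl(diphenyl)silyl]oxy}methyl)-1,5-dimethyl-5-(4-methylpent-3-en-1-yl)-12-oxabicyclo[9.1.0]dodeca-3,7-dien-2-ol (C1 geometry unchanged; only its CIP label changes)
Conditions: NaBH4, CeCl3·7H2O, MeOH, −78 °C
Reagents that add atoms: none
Why: Luche 1,2-reduction of the α,β-epoxy enone under cerium chelation of the carbonyl and oxirane oxygens delivers hydride anti to the oxirane C1–C11 bond and gives the erythro (anti) epoxy alcohol, that is 2S, while the neopentyl-type C4 terminus disfavours 1,4-reduction.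

Step 13
Reactants: 24 (1S,2S,3E,5S,7E,11R)-8-({[tert-butyl(diphenyl)silyl]oxy}methyl)-1,5-dimethyl-5-(4-methylpent-3-en-1-yl)-12-oxabicyclo[9.1.0]dodeca-3,7-dien-2-ol; 25 3-methylbut-2-enoyl chloride
Product: 26 (1R,2S,3E,5S,7E,11R)-8-({[tert-butyl(diphenyl)silyl]oxy}methyl)-1,5-dimethyl-5-(4-methylpent-3-en-1-yl)-12-oxabicyclo[9.1.0]dodeca-3,7-dien-2-yl 3-methylbut-2-enoate
Conditions: pyridine, DMAP (cat.), CH2Cl2, 0 °C to rt
Reagents that add atoms: none
Why: DMAP-catalysed acylation of the secondary allylic alcohol occurs at oxygen with retention at C2, and pyridine as the only base limits vinylketene formation and deconjugation of the senecioyl group.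

Step 14
Reactants: 26 (1R,2S,3E,5S,7E,11R)-8-({[tert-butyl(diphenyl)silyl]oxy}methyl)-1,5-dimethyl-5-(4-methylpent-3-en-1-yl)-12-oxabicyclo[9.1.0]dodeca-3,7-dien-2-yl 3-methylbut-2-enoate
Product: 27 (1R,2S,3E,5S,7E,11R)-8-(hydroxymethyl)-1,5-dimethyl-5-(4-methylpent-3-en-1-yl)-12-oxabicyclo[9.1.0]dodeca-3,7-dien-2-yl 3-methylbut-2-enoate (CNP0318149.1)
Conditions: Bu4NF, AcOH (1:1), THF, 0 °C to rt
Reagents that add atoms: none
Why: Fluoride cleaves the Si–O bond of the TBDPS ether, and buffering with acetic acid protects the epoxide and the ester from base-induced opening or acyl migration.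

## Compound list

1 | geraniol, (2E)-3,7-dimethylocta-2,6-dien-1-ol | CC(C)=CCC/C(C)=C/CO | starting material
2 | diethyl (2E)-3,7-dimethylocta-2,6-dien-1-yl phosphate | CC(C)=CCC/C(C)=C/COP(=O)(OCC)OCC | intermediate
3 | ethynyl(trimethyl)silane | C#C[Si](C)(C)C | starting material
4 | bis(2-methylpropyl)[(trimethylsilyl)ethynyl]aluminium (alkynylalane, not isolated) | CC(C)C[Al](CC(C)C)C#C[Si](C)(C)C | intermediate
5 | [(3S)-3-ethenyl-3,7-dimethyloct-6-en-1-yn-1-yl](trimethyl)silane | CC(C)=CCC[C@@](C)(C=C)C#C[Si](C)(C)C | intermediate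
6 | 9-{(3R)-3,7-dimethyl-3-[(trimethylsilyl)ethynyl]oct-6-en-1-yl}-9-borabicyclo[3.3.1]nonane (alkylborane, not isolated) | CC(C)=CCC[C@@](C)(CCB1C2CCCC1CCC2)C#C[Si](C)(C)C | intermediate
7 | (3S)-3,7-dimethyl-3-[(trimethylsilyl)ethynyl]oct-6-en-1-ol (not isolated) | CC(C)=CCC[C@@](C)(CCO)C#C[Si](C)(C)C | intermediate
8 | (3S)-3-ethynyl-3,7-dimethyloct-6-en-1-ol | CC(C)=CCC[C@@](C)(CCO)C#C | intermediate
9 | (3S)-3-ethynyl-3,7-dimethyloct-6-enal | CC(C)=CCC[C@@](C)(CC=O)C#C | intermediate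
10 | methyl (triphenyl-λ5-phosphanylidene)acetate | COC(=O)C=P(c1ccccc1)(c1ccccc1)c1ccccc1 | starting material
11 | 2-(2-bromoethyl)-1,3-dioxolane | BrCCC1OCCO1 | starting material
12 | [4-(1,3-dioxolan-2-yl)-1-methoxy-1-oxobutan-2-yl](triphenyl)phosphonium bromide (not isolated) | COC(=O)C(CCC1OCCO1)[P+](c1ccccc1)(c1ccccc1)c1ccccc1.[Br-] | intermediate
13 | methyl 4-(1,3-dioxolan-2-yl)-2-(triphenyl-λ5-phosphanylidene)butanoate | COC(=O)C(CCC1OCCO1)=P(c1ccccc1)(c1ccccc1)c1ccccc1 | intermediate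
14 | methyl (2E,5S)-2-[2-(1,3-dioxolan-2-yl)ethyl]-5-ethynyl-5,9-dimethyldeca-2,8-dienoate | COC(=O)/C(CCC1OCCO1)=C/C[C@](C)(CCC=C(C)C)C#C | intermediate
15 | (2E,5S)-2-[2-(1,3-dioxolan-2-yl)ethyl]-5-ethynyl-5,9-dimethyldeca-2,8-dien-1-ol | OC/C(CCC1OCCO1)=C/C[C@](C)(CCC=C(C)C)C#C | intermediate
16 | tert-butyl({(2E,5S)-2-[2-(1,3-dioxolan-2-yl)ethyl]-5-ethynyl-5,9-dimethyldeca-2,8-dien-1-yl}oxy)diphenylsilane | CC(C)(C)[Si](OC/C(CCC1OCCO1)=C/C[C@](C)(CCC=C(C)C)C#C)(c1ccccc1)c1ccccc1 | intermediate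
17 | 2-chloropropanoyl chloride (racemic) | CC(Cl)C(Cl)=O | starting material
18 | (E)-alkenyl(chloro)zirconocene formed from 16 (not isolated) | Cl[Zr](C1C=CC=C1)(C1C=CC=C1)/C=C/[C@@](C)(CCC=C(C)C)C/C=C(/CO[Si](c1ccccc1)(c1ccccc1)C(C)(C)C)CCC1OCCO1 | intermediate
19 | (4E,6S,8E)-9-({[tert-butyl(diphenyl)silyl]oxy}methyl)-2-chloro-11-(1,3-dioxolan-2-yl)-6-methyl-6-(4-methylpent-3-en-1-yl)undeca-4,8-dien-3-one (both C2 epimers) | CC(Cl)C(=O)/C=C/[C@@](C)(CCC=C(C)C)C/C=C(/CO[Si](c1ccccc1)(c1ccccc1)C(C)(C)C)CCC1OCCO1 | intermediate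
20 | (4E,7S,8E)-4-({[tert-butyl(diphenyl)silyl]oxy}methyl)-11-chloro-7-methyl-7-(4-methylpent-3-en-1-yl)-10-oxododeca-4,8-dienal (both C11 epimers) | CC(Cl)C(=O)/C=C/[C@@](C)(CCC=C(C)C)C/C=C(/CO[Si](c1ccccc1)(c1ccccc1)C(C)(C)C)CCC=O | intermediate
21 | caesium enolate of 20 at the chloro ketone (enolate geometry not defined, not isolated) | CC(Cl)=C([O-])/C=C/[C@@](C)(CCC=C(C)C)C/C=C(/CO[Si](c1ccccc1)(c1ccccc1)C(C)(C)C)CCC=O.[Cs+] | intermediate
22 | caesium alkoxide of the 11-membered chlorohydrin (ring C–C bond formed, C–Cl carbon S, carbinolate carbon R, not isolated) | CC(C)=CCC[C@]1(C)/C=C/C(=O)[C@@](C)(Cl)[C@H]([O-])CC/C(CO[Si](c2ccccc2)(c2ccccc2)C(C)(C)C)=C\C1.[Cs+] | intermediate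
23 | (1R,3E,5S,7E,11R)-8-({[tert-butyl(diphenyl)silyl]oxy}methyl)-1,5-dimethyl-5-(4-methylpent-3-en-1-yl)-12-oxabicyclo[9.1.0]dodeca-3,7-dien-2-one | CC(C)=CCC[C@]1(C)/C=C/C(=O)[C@]2(C)O[C@@H]2CC/C(CO[Si](c3ccccc3)(c3ccccc3)C(C)(C)C)=C\C1 | intermediate
24 | (1S,2S,3E,5S,7E,11R)-8-({[tert-butyl(diphenyl)silyl]oxy}methyl)-1,5-dimethyl-5-(4-methylpent-3-en-1-yl)-12-oxabicyclo[9.1.0]dodeca-3,7-dien-2-ol | CC(C)=CCC[C@]1(C)/C=C/[C@H](O)[C@]2(C)O[C@@H]2CC/C(CO[Si](c3ccccc3)(c3ccccc3)C(C)(C)C)=C\C1 | intermediate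
25 | 3-methylbut-2-enoyl chloride | CC(C)=CC(Cl)=O | starting material
26 | (1R,2S,3E,5S,7E,11R)-8-({[tert-butyl(diphenyl)silyl]oxy}methyl)-1,5-dimethyl-5-(4-methylpent-3-en-1-yl)-12-oxabicyclo[9.1.0]dodeca-3,7-dien-2-yl 3-methylbut-2-enoate | CC(C)=CCC[C@]1(C)/C=C/[C@H](OC(=O)C=C(C)C)[C@]2(C)O[C@@H]2CC/C(CO[Si](c3ccccc3)(c3ccccc3)C(C)(C)C)=C\C1 | intermediate
27 | (1R,2S,3E,5S,7E,11R)-8-(hydroxymethyl)-1,5-dimethyl-5-(4-methylpent-3-en-1-yl)-12-oxabicyclo[9.1.0]dodeca-3,7-dien-2-yl 3-methylbut-2-enoate | CC(C)=CCC[C@]1(C)/C=C/[C@H](OC(=O)C=C(C)C)[C@]2(C)O[C@@H]2CC/C(CO)=C\C1 | target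

## Step count and risks

Total step count: 14. Longest linear sequence: 13 steps (geraniol to 27: steps 1–4 and 6–14; step 5 makes the ylide).

**Risk 1, step 11 (macrocyclising Darzens: ring closure against oligomerisation, and cis/facial selectivity of the oxirane).** The fallback sets out from 16 and comes back at 24. It forms the oxirane under reagent control before the ring and closes the carbocycle at C2–C3 instead.
- Hydrozirconation of 16 (Cp2Zr(H)Cl) and quenching with iodine gives tert-butyl({(2E,5S,6E)-2-[2-(1,3-dioxolan-2-yl)ethyl]-7-iodo-5-methyl-5-(4-methylpent-3-en-1-yl)hepta-2,6-dien-1-yl}oxy)diphenylsilane F1.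
- Acetal hydrolysis (PPTS, wet acetone) gives the aldehyde (4E,7S,8E)-4-({[tert-butyl(diphenyl)silyl]oxy}methyl)-9-iodo-7-methyl-7-(4-methylpent-3-en-1-yl)nona-4,8-dienal F2.
- Still–Gennari olefination with ethyl 2-[bis(2,2,2-trifluoroethoxy)phosphoryl]propanoate (KN(SiMe3)2, 18-crown-6, THF, −78 °C) gives the (Z)-enoate ethyl (2Z,6E,9S,10E)-6-({[tert-butyl(diphenyl)silyl]oxy}methyl)-11-iodo-2,9-dimethyl-9-(4-methylpent-3-en-1-yl)undeca-2,6,10-trienoate F3.
- iBu2AlH reduction gives the (Z)-allylic alcohol (2Z,6E,9S,10E)-6-({[tert-butyl(diphenyl)silyl]oxy}methyl)-11-iodo-2,9-dimethyl-9-(4-methylpent-3-en-1-yl)undeca-2,6,10-trien-1-ol F4.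
- Sharpless asymmetric epoxidation (Ti(OiPr)4, L-(+)-diethyl tartrate, t-BuOOH, 4 Å sieves, −20 °C) gives [(2S,3R)-3-[(3E,6S,7E)-3-({[tert-butyl(diphenyl)silyl]oxy}methyl)-8-iodo-6-methyl-6-(4-methylpent-3-en-1-yl)octa-3,7-dien-1-yl]-2-methyloxiran-2-yl]methanol F5. The cis geometry is fixed by the Z alkene and the face by the tartrate.
- Dess–Martin oxidation gives the epoxy aldehyde (2R,3R)-3-[(3E,6S,7E)-3-({[tert-butyl(diphenyl)silyl]oxy}methyl)-8-iodo-6-methyl-6-(4-methylpent-3-en-1-yl)octa-3,7-dien-1-yl]-2-methyloxirane-2-carbaldehyde F6.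
- Nozaki–Hiyama–Kishi macrocyclisation (CrCl2, NiCl2 (cat.), DMSO, high dilution) closes the ring and gives 24. Any C2 epimer is oxidised to 23 and passed through step 12.

**Risk 2, step 2 (enantioselectivity and SN2′ selectivity with an alkyl-substituted phosphate and a silylalkynyl alane).** The fallback sets out from 1 and comes back at 9. It takes the quaternary centre from a Sharpless epoxide by a stereospecific 1,2-shift.
- Asymmetric epoxidation of geraniol 1 (Ti(OiPr)4, L-(+)-diethyl tartrate, t-BuOOH) gives [(2S,3S)-3-methyl-3-(4-methylpent-3-en-1-yl)oxiran-2-yl]methanol F7.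
- TBSCl/imidazole gives tert-butyl(dimethyl){[(2S,3S)-3-methyl-3-(4-methylpent-3-en-1-yl)oxiran-2-yl]methoxy}silane F8.
- Rearrangement with methylaluminium bis(4-bromo-2,6-di-tert-butylphenoxide) (CH2Cl2, −78 °C; anti 1,2-shift of the siloxymethyl group onto the tertiary carbon) gives (2S)-2-({[tert-butyl(dimethyl)silyl]oxy}methyl)-2,6-dimethylhept-5-enal F9 with transfer of the epoxide chirality.
- Ohira–Bestmann alkynylation (dimethyl (1-diazo-2-oxopropyl)phosphonate, K2CO3, MeOH) gives tert-butyl{[(2R)-2-ethynyl-2,6-dimethylhept-5-en-1-yl]oxy}dimethylsilane F10.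
- Bu4NF gives (2R)-2-ethynyl-2,6-dimethylhept-5-en-1-ol F11.
- Dess–Martin oxidation gives (2R)-2-ethynyl-2,6-dimethylhept-5-enal F12.
- Wittig reaction with Ph3P=CHOMe gives (3S)-3-ethynyl-1-methoxy-3,7-dimethylocta-1,6-diene F13 (E/Z mixture).
- Mild aqueous acid (HCl, THF) hydrolyses the enol ether to 9.

**Risk 3, step 12 (facial selectivity of hydride addition inside the macrocycle).** The fallback sets out from 23 and comes back at 26. If reduction gives mainly the C2 epimer (1S,2R,3E,5S,7E,11R)-8-({[tert-butyl(diphenyl)silyl]oxy}methyl)-1,5-dimethyl-5-(4-methylpent-3-en-1-yl)-12-oxabicyclo[9.1.0]dodeca-3,7-dien-2-ol F14, that alcohol is esterified with inversion by a Mitsunobu reaction with 3-methylbut-2-enoic acid (PPh3, DIAD, toluene, 0 °C to rt). This gives 26 directly and replaces step 13.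

Further compounds
F1 | step 11 | tert-butyl({(2E,5S,6E)-2-[2-(1,3-dioxolan-2-yl)ethyl]-7-iodo-5-methyl-5-(4-methylpent-3-en-1-yl)hepta-2,6-dien-1-yl}oxy)diphenylsilane | I/C=C/[C@@](C)(CCC=C(C)C)C/C=C(/CO[Si](c1ccccc1)(c1ccccc1)C(C)(C)C)CCC1OCCO1
F2 | step 11 | (4E,7S,8E)-4-({[tert-butyl(diphenyl)silyl]oxy}methyl)-9-iodo-7-methyl-7-(4-methylpent-3-en-1-yl)nona-4,8-dienal | I/C=C/[C@@](C)(CCC=C(C)C)C/C=C(/CO[Si](c1ccccc1)(c1ccccc1)C(C)(C)C)CCC=O
F3 | step 11 | ethyl (2Z,6E,9S,10E)-6-({[tert-butyl(diphenyl)silyl]oxy}methyl)-11-iodo-2,9-dimethyl-9-(4-methylpent-3-en-1-yl)undeca-2,6,10-trienoate | I/C=C/[C@@](C)(CCC=C(C)C)C/C=C(/CO[Si](c1ccccc1)(c1ccccc1)C(C)(C)C)CC/C=C(/C)C(=O)OCC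
F4 | step 11 | (2Z,6E,9S,10E)-6-({[tert-butyl(diphenyl)silyl]oxy}methyl)-11-iodo-2,9-dimethyl-9-(4-methylpent-3-en-1-yl)undeca-2,6,10-trien-1-ol | I/C=C/[C@@](C)(CCC=C(C)C)C/C=C(/CO[Si](c1ccccc1)(c1ccccc1)C(C)(C)C)CC/C=C(/C)CO
F5 | step 11 | [(2S,3R)-3-[(3E,6S,7E)-3-({[tert-butyl(diphenyl)silyl]oxy}methyl)-8-iodo-6-methyl-6-(4-methylpent-3-en-1-yl)octa-3,7-dien-1-yl]-2-methyloxiran-2-yl]methanol | OC[C@]1(C)O[C@@H]1CC/C(CO[Si](c2ccccc2)(c2ccccc2)C(C)(C)C)=C\C[C@](C)(CCC=C(C)C)/C=C/I
F6 | step 11 | (2R,3R)-3-[(3E,6S,7E)-3-({[tert-butyl(diphenyl)silyl]oxy}methyl)-8-iodo-6-methyl-6-(4-methylpent-3-en-1-yl)octa-3,7-dien-1-yl]-2-methyloxirane-2-carbaldehyde | O=C[C@]1(C)O[C@@H]1CC/C(CO[Si](c2ccccc2)(c2ccccc2)C(C)(C)C)=C\C[C@](C)(CCC=C(C)C)/C=C/I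
F7 | step 2 | [(2S,3S)-3-methyl-3-(4-methylpent-3-en-1-yl)oxiran-2-yl]methanol | CC(C)=CCC[C@]1(C)O[C@H]1CO
F8 | step 2 | tert-butyl(dimethyl){[(2S,3S)-3-methyl-3-(4-methylpent-3-en-1-yl)oxiran-2-yl]methoxy}silane | CC(C)=CCC[C@]1(C)O[C@H]1CO[Si](C)(C)C(C)(C)C
F9 | step 2 | (2S)-2-({[tert-butyl(dimethyl)silyl]oxy}methyl)-2,6-dimethylhept-5-enal | CC(C)=CCC[C@@](C)(CO[Si](C)(C)C(C)(C)C)C=O
F10 | step 2 | tert-butyl{[(2R)-2-ethynyl-2,6-dimethylhept-5-en-1-yl]oxy}dimethylsilane | CC(C)=CCC[C@@](C)(CO[Si](C)(C)C(C)(C)C)C#C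
F11 | step 2 | (2R)-2-ethynyl-2,6-dimethylhept-5-en-1-ol | CC(C)=CCC[C@@](C)(CO)C#C
F12 | step 2 | (2R)-2-ethynyl-2,6-dimethylhept-5-enal | CC(C)=CCC[C@@](C)(C=O)C#C
F13 | step 2 | (3S)-3-ethynyl-1-methoxy-3,7-dimethylocta-1,6-diene (E/Z mixture) | CC(C)=CCC[C@@](C)(C=COC)C#C
F14 | step 12 | (1S,2R,3E,5S,7E,11R)-8-({[tert-butyl(diphenyl)silyl]oxy}methyl)-1,5-dimethyl-5-(4-methylpent-3-en-1-yl)-12-oxabicyclo[9.1.0]dodeca-3,7-dien-2-ol | CC(C)=CCC[C@]1(C)/C=C/[C@@H](O)[C@]2(C)O[C@@H]2CC/C(CO[Si](c3ccccc3)(c3ccccc3)C(C)(C)C)=C\C1
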